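Its constants belong to no real substance; the rest is arithmetic.

The easy step is to set what the solid E can hand to the solution beside what the enzyme D can take from it.

    Z + D → G + D, rate k1*[Z]*[D]/(1 + ([Z]/Km1) + ([Z]/Ksi1)^2) (Km1 = 1.3 mM, Ksi1 = 10 mM, k1 = 1.4 × 10⁵ M⁻¹ h⁻¹)
    E ⇌ Z, rate k2*(cs2 - [Z]) while solid is left; crystals form when [Z] > cs2 (cs2 = 3.0 mM, k2 = 1.2 h⁻¹)
    Z ⇌ X (K3 = 2.0, k3 = 0.18 h⁻¹)
    Q ⇌ G, rate k4*(cs4 - [G]) while solid is left; crystals form when [G] > cs4 (cs4 = 4.8 mM, k4 = 7.7 h⁻¹)

E 11 mM; D 6.0 µM; time 30 h

- amber: doubling the amount of D, all else as stated
- violet: doubling the solubility in step 4, all else as stated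
- green: doubling the solubility in step 2, all else as stated
- red: doubling the dissolution coefficient of step 4, all else as stated

1. how much G and Q together there is at 30 h, in percent of the E charged
2. the change that raises the amount of G and Q together at 30 h, in percent of the E charged most ("none" if none brings more than 2 percentage points) (amber / violet / green / red / none)
3. amount of G and Q together at 30 h, in percent of the E charged, after red

- what is said of G includes Q
- E, Q is a solid; its amount is given per volume of the solution
- at the start none of E is in solution
- run time (flask): 30 h

In the flask E first dissolves at 3.60 mM h⁻¹, while D, with Z at its solubility, turns over 0.742 mM h⁻¹. That first supply is faster than this use, so I hold Z near solubility while solid lasts. Z also leaks into X, at first at 0.540 mM h⁻¹, so I reckon that E lasts about 8.58 h. By then D has made 6.37 mM of G, and 4.63 mM waits as Z and X.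

After that X returns to Z with constant 0.0900 h⁻¹. With Z below 1.3 mM, D removes it in a pseudo-first-order way with constant 0.840 h⁻¹. That is faster than the return, so the return is the rate-limiting step of this tail. Draining at 0.0900 h⁻¹ over the remaining time gives 93.9%.

That link is weak, because returned Z can go back to X with constant 0.18 h⁻¹, slower than 0.840 h⁻¹ but still a share of 17.6% of what happens to it. The constant to use is 0.0741 h⁻¹, the drain constant: the return constant of X times the share of returning Z that D catches. It leaves 0.948 mM, so I commit to 91.4%.

The same chain with D doubled (amber) gives 96.4%, a gain of 5 percentage points. Green gives 90.7%. Red and violet touch the crystals of G, and G stands in no rate law of E, Z or X, so I keep 91.4% for them.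

The forecast says 91.5%, best amber, and 91.5% after red, on these grounds: “Crystallisation of G does not feed back on any step”.

The flask gives 92.4%, best amber with 5 points, and 92.4% after red. At 30.0 h X stands at 6.88% of the E charged and Z at 0.689%. I now apply the drain constant from there: the unconverted 7.60% shrinks over the next 30.0 h to 0.819%. At 60.0 h the flask holds 99.1% of G and Q.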